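**Strategy.** The route rests on opening the central bond of a bicyclo[1.1.0]butane with a four-carbon unit. In the target the cyclobutane carbons C2 (quaternary, methyl) and C7 (CH) are 1,3 to each other, and the chain C3–C4–C5–C6 spans exactly these two atoms, so the seven- and four-membered rings together form a bicyclo[4.1.1]octane. A radical (4+3) annulation of an enantioenriched bicyclobutane with 4-bromo-4-methylpent-1-en-3-one forms C6–C7 and C2–C3 in one operation and fixes all four cyclobutane stereocentres. The bicyclobutane comes from propyne by two carbene additions; its two wing substituents later close the cyclohexanone, and the enone left in the new bridge becomes the triol triester.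

Key step: step 7

Numbering used below: tricyclo[5.4.0.0(2,8)]undecane. C1, C2, C7 and C8 are the cyclobutane (C2 quaternary with CH3, C7 the CH next to C6). C3–C6 are the four-carbon bridge (C6 = CMe2). C9–C11 are the three-carbon bridge (C9 = CHCH3, C11 = C=O).

Assumption: the (R,R) antipode of the dirhodium catalyst in step 1 and the (S)-oxazaborolidine in step 11 are taken to give the stated configurations (the latter with the quaternary flank as the large group); should either sense be reversed, the antipodal catalyst is used.

Step 1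
Reactants: 1 propyne; 2 ethyl diazoacetate
Product: 3 ethyl (S)-2-methylcycloprop-2-ene-1-carboxylate
Conditions: Rh2(OAc)(DPTI)3 [DPTI = (4R,5R)-4,5-diphenyl-1-triflylimidazolidin-2-onate, 0.5 mol%], CH2Cl2, 0 °C, 2 added slowly to excess 1
Reagents that add atoms: none
Why: Enantioselective cyclopropenation of a terminal alkyne by a chiral dirhodium carbenoid, in which the catalyst differentiates the two faces of the carbene and sets the ring stereocentre from which all later ones are relayed.

Step 2
Reactants: 3 ethyl (S)-2-methylcycloprop-2-ene-1-carboxylate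
Product: 4 (S)-(2-methylcycloprop-2-en-1-yl)methanol
Conditions: iBu2AlH (2.2 equiv), CH2Cl2, −78 °C to 0 °C; Rochelle salt
Reagents that add atoms: none
Why: Hydride reduction of the ester to the primary alcohol, a reaction known for cyclopropenyl esters, leaves the strained alkene and the stereocentre untouched.

Step 3
Reactants: 4 (S)-(2-methylcycloprop-2-en-1-yl)methanol
Product: 5 (S)-triethyl[(2-methylcycloprop-2-en-1-yl)methoxy]silane
Conditions: Et3SiCl, imidazole, CH2Cl2, 0 °C
Reagents that add atoms: chlorotriethylsilane, CC[Si](Cl)(CC)CC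
Why: Silyl ether formation protects the alcohol against O–H insertion in the carbene step and gives a group that a later Swern oxidation removes directly.

Step 4
Reactants: 6 1-aminopropan-2-one hydrochloride
Product: 7 1-diazopropan-2-one
Conditions: NaNO2, H2O/CH2Cl2, 0 °C
Reagents that add atoms: sodium nitrite, [Na+].[O-]N=O
Why: Diazotisation of an alpha-amino ketone salt gives the diazonium ion, which loses its acidic alpha-proton to the stabilised diazo ketone, as in the preparation of diazoacetates from glycine esters.

Step 5
Reactants: 5 (S)-triethyl[(2-methylcycloprop-2-en-1-yl)methoxy]silane; 7 1-diazopropan-2-one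
Product: 8 1-{1-methyl-4-[(triethylsilyloxy)methyl]bicyclo[1.1.0]butan-2-yl}ethan-1-one, both wing substituents exo
Conditions: [Cu(MeCN)4]PF6 (5 mol%), CH2Cl2, rt, 7 added over 6 h
Reagents that add atoms: none
Why: Copper-carbenoid cyclopropanation of the strained cyclopropene double bond (the double carbene addition route from alkynes to bicyclobutanes) should occur anti to the silyloxymethyl group, and the acetyl group takes the less crowded exo position, to which an endo epimer can equilibrate through its enol.

Step 6
Reactants: 9 2-bromo-2-methylpropanoyl bromide; 10 trimethyl(vinyl)silane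
Product: 11 4-bromo-4-methylpent-1-en-3-one
Conditions: AlCl3 (1.1 equiv), CH2Cl2, −78 °C to −20 °C
Reagents that add atoms: none
Why: Friedel–Crafts acylation of a vinylsilane with ipso-substitution of silicon gives the vinyl ketone and leaves the tertiary bromide intact.

Step 7
Reactants: 8 1-{1-methyl-4-[(triethylsilyloxy)methyl]bicyclo[1.1.0]butan-2-yl}ethan-1-one; 11 4-bromo-4-methylpent-1-en-3-one
Product: 13 8-acetyl-2,2,6-trimethyl-7-[(triethylsilyloxy)methyl]bicyclo[4.1.1]oct-4-en-3-one with the C7 and C8 substituents both anti to the C2–C5 bridge, via alpha-bromo ketone 12 (not isolated)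
Conditions: Ir(ppy)3 (1 mol%), 450 nm LEDs, MeCN (0.02 M), rt, 11 added over 8 h to 8 (1.5 equiv); then DBU (2 equiv), 40 °C
Reagents that add atoms: none
Why: Proposed new method: the excited iridium photocatalyst reduces the tertiary C–Br bond of 11 to an electrophilic alpha-keto tertiary radical, which attacks the electron-rich central sigma bond of 8 at the unsubstituted bridgehead from the concave face with release of ring strain; the resulting tertiary cyclobutyl radical at the methyl-bearing carbon then adds to the terminal carbon of the tethered vinyl ketone, bromine-atom transfer from 11 carries the chain to 12, and DBU eliminates HBr. The closest known reaction types are atom-transfer radical additions of alpha-bromocarbonyl compounds and of polyhalomethanes or sulfonyl halides across the central bond of propellanes and bicyclobutanes, and atom-transfer radical cyclisations onto enones. The four-membered ring is not closed but unveiled by cleavage of the central bond, and the seven-membered ring closes by 7-endo-trig radical cyclisation, which gives the bicyclo[4.1.1]octane. Both former bridgeheads react with inversion, so the new bridge lies on the face opposite to the two exo wing substituents of 8; the substrate alone therefore fixes the relative configuration of all four cyclobutane carbons, and the C–Br stereocentre of 12 is erased in the elimination. The step needs attack at the CH rather than the C–CH3 bridgehead, which sterics and the formation of a tertiary radical secure, and ring closure rather than intermolecular capture of the cyclobutyl radical, which the cis-1,3 disposition on the flexible cyclobutane, the gem-dimethyl group and the slow addition of 11 are meant to secure.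

Step 8
Reactants: 13 8-acetyl-2,2,6-trimethyl-7-[(triethylsilyloxy)methyl]bicyclo[4.1.1]oct-4-en-3-one
Product: 14 8-acetyl-2,2,6-trimethyl-3-oxobicyclo[4.1.1]oct-4-ene-7-carbaldehyde
Conditions: (COCl)2, DMSO, CH2Cl2, −78 °C to −40 °C; Et3N
Reagents that add atoms: none
Why: Swern oxidation, under which a primary triethylsilyl ether is cleaved by the chlorosulfonium salt and oxidised directly to the aldehyde while the ketone and the enone are inert.

Step 9
Reactants: 14 8-acetyl-2,2,6-trimethyl-3-oxobicyclo[4.1.1]oct-4-ene-7-carbaldehyde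
Product: 16 2,6,6-trimethyltricyclo[5.4.0.0(2,8)]undeca-3,9-diene-5,11-dione, via aldol adduct 15 (not isolated)
Conditions: pyrrolidine (20 mol%), AcOH (20 mol%), toluene, 50 °C
Reagents that add atoms: none
Why: Intramolecular aldol condensation of the methyl ketone onto the aldehyde closes the six-membered ring as a bicyclo[3.1.1]heptenone, possible because both wing groups point to the face away from the four-carbon bridge, and both alpha-centres can equilibrate through their enols if needed.

Step 10
Reactants: 16 2,6,6-trimethyltricyclo[5.4.0.0(2,8)]undeca-3,9-diene-5,11-dione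
Product: 17 2,6,6,9-tetramethyl-11-(trimethylsilyloxy)tricyclo[5.4.0.0(2,8)]undeca-3,10-dien-5-one with the 9-methyl group syn to C7
Conditions: Me2CuLi (1.05 equiv), Me3SiCl, THF, −78 °C; Et3N, pentane
Reagents that add atoms: lithium dimethylcuprate, [Li+].C[Cu-]C; chlorotrimethylsilane, C[Si](C)(C)Cl
Why: Conjugate addition of a Gilman cuprate with silyl trapping should take the strained, unhindered bicyclo[3.1.1]heptenone in preference to the enone whose beta-carbon is neopentylic, and the methyl group should enter from the C7–H side, anti to the methyl-bearing C2, as in cuprate additions to apoverbenone, which sets C9.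

Step 11
Reactants: 17 2,6,6,9-tetramethyl-11-(trimethylsilyloxy)tricyclo[5.4.0.0(2,8)]undeca-3,10-dien-5-one
Product: 19 (5R)-5-hydroxy-2,6,6,9-tetramethyltricyclo[5.4.0.0(2,8)]undec-3-en-11-one with the 5-hydroxyl on the face toward C8, via silyl enol ether carbinol 18 (not isolated)
Conditions: (S)-Me-CBS oxazaborolidine (20 mol%), catecholborane, toluene, −78 °C; then 1 M HCl, THF, 0 °C
Reagents that add atoms: none
Why: Corey–Bakshi–Shibata reduction of the only free ketone (C11 is masked as its silyl enol ether) sets C5 by reagent control, needed because C5 lies too far from the differentiating centres for substrate control, and the acid work-up returns the C11 ketone.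

Step 12
Reactants: 19 (5R)-5-hydroxy-2,6,6,9-tetramethyltricyclo[5.4.0.0(2,8)]undec-3-en-11-one
Product: 20 3,4,5-trihydroxy-2,6,6,9-tetramethyltricyclo[5.4.0.0(2,8)]undecan-11-one with the 3- and 4-hydroxyls cis on the face toward C1 and trans to the 5-hydroxyl
Conditions: OsO4 (2 mol%), NMO, acetone/H2O, rt
Reagents that add atoms: N-methylmorpholine N-oxide, C[N+]1([O-])CCOCC1; water, O
Why: Upjohn dihydroxylation, in which osmium tetroxide should add to the face of the ring cis-alkene anti to the allylic hydroxyl, the usual outcome for osmylation of allylic alcohols, gives the 3,4-cis-diol trans to the C5 oxygen.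

Step 13
Reactants: 20 3,4,5-trihydroxy-2,6,6,9-tetramethyltricyclo[5.4.0.0(2,8)]undecan-11-one
Product: 21 3,5-dihydroxy-2,6,6,9-tetramethyl-11-oxotricyclo[5.4.0.0(2,8)]undecan-4-yl acetate
Conditions: Ac2O (1.05 equiv), pyridine, CH2Cl2, −20 °C
Reagents that add atoms: acetic anhydride, CC(=O)OC(C)=O
Why: Selective acylation, in which the C4 hydroxyl, the only one not flanked by a quaternary carbon, should be acetylated first.

Step 14
Reactants: 21 3,5-dihydroxy-2,6,6,9-tetramethyl-11-oxotricyclo[5.4.0.0(2,8)]undecan-4-yl acetate
Product: 23 4-acetoxy-2,6,6,9-tetramethyl-11-oxotricyclo[5.4.0.0(2,8)]undecane-3,5-diyl bis[(Z)-2-methylbut-2-enoate] (CNP0197834.1), via 5-monoangelate 22 (not isolated)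
Conditions: angelic acid (3 equiv), 2,4,6-trichlorobenzoyl chloride (3 equiv), Et3N, toluene, rt; then 21, 80 °C
Reagents that add atoms: angelic acid, (Z)-2-methylbut-2-enoic acid, C/C=C(/C)C(=O)O
Why: Yamaguchi-type esterification through the mixed anhydride without a nucleophilic catalyst should acylate the two neopentylic hydroxyls and avoid isomerisation of the (Z)-acyl group to the tiglate.

**Compound list**

1 | propyne | CC#C | starting material
2 | ethyl diazoacetate | CCOC(=O)C=[N+]=[N-] | starting material
3 | ethyl (S)-2-methylcycloprop-2-ene-1-carboxylate | CC1=C[C@@H]1C(=O)OCC | intermediate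
4 | (S)-(2-methylcycloprop-2-en-1-yl)methanol | CC1=C[C@@H]1CO | intermediate
5 | (S)-triethyl[(2-methylcycloprop-2-en-1-yl)methoxy]silane | CC1=C[C@@H]1CO[Si](CC)(CC)CC | intermediate
6 | 1-aminopropan-2-one hydrochloride | CC(=O)C[NH3+].[Cl-] | starting material
7 | 1-diazopropan-2-one | CC(=O)C=[N+]=[N-] | intermediate
8 | 1-{1-methyl-4-[(triethylsilyloxy)methyl]bicyclo[1.1.0]butan-2-yl}ethan-1-one, acetyl and silyloxymethyl both exo | C[C@@]12[C@@H](CO[Si](CC)(CC)CC)[C@@H]1[C@H]2C(C)=O | intermediate
9 | 2-bromo-2-methylpropanoyl bromide | CC(C)(Br)C(=O)Br | starting material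
10 | trimethyl(vinyl)silane | C=C[Si](C)(C)C | starting material
11 | 4-bromo-4-methylpent-1-en-3-one | C=CC(=O)C(C)(C)Br | intermediate
12 | 8-acetyl-4-bromo-2,2,6-trimethyl-7-[(triethylsilyloxy)methyl]bicyclo[4.1.1]octan-3-one, C4 epimers, C7 and C8 substituents anti to the C2–C5 bridge | O=C1C(Br)C[C@]2(C)[C@@H](CO[Si](CC)(CC)CC)[C@@H]([C@H]2C(C)=O)C1(C)C | intermediate
13 | 8-acetyl-2,2,6-trimethyl-7-[(triethylsilyloxy)methyl]bicyclo[4.1.1]oct-4-en-3-one, C7 and C8 substituents anti to the C2–C5 bridge | O=C1C=C[C@]2(C)[C@@H](CO[Si](CC)(CC)CC)[C@@H]([C@H]2C(C)=O)C1(C)C | intermediate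
14 | 8-acetyl-2,2,6-trimethyl-3-oxobicyclo[4.1.1]oct-4-ene-7-carbaldehyde | O=C1C=C[C@]2(C)[C@@H](C=O)[C@@H]([C@H]2C(C)=O)C1(C)C | intermediate
15 | 9-hydroxy-2,6,6-trimethyltricyclo[5.4.0.0(2,8)]undec-3-ene-5,11-dione, C9 epimers | O=C1C=C[C@]2(C)[C@@H]3[C@@H]([C@H]2C(=O)CC3O)C1(C)C | intermediate
16 | 2,6,6-trimethyltricyclo[5.4.0.0(2,8)]undeca-3,9-diene-5,11-dione | O=C1C=C[C@]2(C)[C@@H]3[C@@H]([C@H]2C(=O)C=C3)C1(C)C | intermediate
17 | 2,6,6,9-tetramethyl-11-(trimethylsilyloxy)tricyclo[5.4.0.0(2,8)]undeca-3,10-dien-5-one, 9-methyl syn to C7 | O=C1C=C[C@]2(C)[C@@H]3[C@@H]([C@H]2C(O[Si](C)(C)C)=C[C@H]3C)C1(C)C | intermediate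
18 | (5R)-2,6,6,9-tetramethyl-11-(trimethylsilyloxy)tricyclo[5.4.0.0(2,8)]undeca-3,10-dien-5-ol | O[C@@H]1C=C[C@]2(C)[C@@H]3[C@@H]([C@H]2C(O[Si](C)(C)C)=C[C@H]3C)C1(C)C | intermediate
19 | (5R)-5-hydroxy-2,6,6,9-tetramethyltricyclo[5.4.0.0(2,8)]undec-3-en-11-one, 5-OH on the face toward C8 | O[C@@H]1C=C[C@]2(C)[C@@H]3[C@@H]([C@H]2C(=O)C[C@H]3C)C1(C)C | intermediate
20 | 3,4,5-trihydroxy-2,6,6,9-tetramethyltricyclo[5.4.0.0(2,8)]undecan-11-one, 3- and 4-OH cis on the face toward C1, 5-OH trans to them | O[C@@H]1[C@@H](O)[C@@H](O)[C@]2(C)[C@@H]3[C@@H]([C@H]2C(=O)C[C@H]3C)C1(C)C | intermediate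
21 | 3,5-dihydroxy-2,6,6,9-tetramethyl-11-oxotricyclo[5.4.0.0(2,8)]undecan-4-yl acetate | O[C@@H]1[C@@H](OC(C)=O)[C@@H](O)[C@]2(C)[C@@H]3[C@@H]([C@H]2C(=O)C[C@H]3C)C1(C)C | intermediate
22 | 4-acetoxy-3-hydroxy-2,6,6,9-tetramethyl-11-oxotricyclo[5.4.0.0(2,8)]undecan-5-yl (Z)-2-methylbut-2-enoate | C/C=C(/C)C(=O)O[C@@H]1[C@@H](OC(C)=O)[C@@H](O)[C@]2(C)[C@@H]3[C@@H]([C@H]2C(=O)C[C@H]3C)C1(C)C | intermediate
23 | 4-acetoxy-2,6,6,9-tetramethyl-11-oxotricyclo[5.4.0.0(2,8)]undecane-3,5-diyl bis[(Z)-2-methylbut-2-enoate] | C/C=C(/C)C(=O)O[C@@H]1[C@@H](OC(C)=O)[C@@H](OC(=O)/C(C)=C\C)[C@]2(C)[C@@H]3[C@@H]([C@H]2C(=O)C[C@H]3C)C1(C)C | target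

**Step count.** Total: 14 steps. Longest linear sequence: 12 steps (steps 1, 2, 3, 5, 7, 8, 9, 10, 11, 12, 13, 14).

**Steps most likely to fail**

Step 7 (proposed new method). The cyclobutyl radical may be captured between molecules, by a second vinyl ketone or by early bromine transfer, before the seven-membered ring closes. The vinyl ketone may also oligomerise, and ring closure is slowed because it forces the two wing groups into a 1,3-diaxial arrangement. The fallback separates the two bond formations and uses known reaction types; it sets out from 8 and 9 and returns at 13. Acylation of ethylene with 9 (AlBr3) should give 1,4-dibromo-4-methylpentan-3-one F1, which carries no radical acceptor. Atom-transfer radical addition of F1 across the central bond of 8 (CuBr, tris(2-pyridylmethyl)amine, MeCN), as known for polyhalomethanes and sulfonyl halides with bicyclobutanes, should give the open 1,3-adduct, tertiary cyclobutyl bromide F2. Et3N then unveils the vinyl ketone F3. Tin hydride cyclisation at high dilution (Bu3SnH, AIBN, toluene, 80 °C) should close the seven-membered ring to the saturated bicyclic ketone F4. IBX dehydrogenation (DMSO, 70 °C) should then give 13; only the bridge ketone can be dehydrogenated, because the acetyl group has no beta-hydrogen that could leave without forming a bridgehead alkene.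

Step 5. Copper-induced ring opening or ene dimerisation of the cyclopropene may outrun carbene transfer, and the facial or exo/endo selectivity may be poor. The fallback sets out from 5 and 7 and returns at 8. Uncatalysed 1,3-dipolar cycloaddition of the diazo ketone to the strained double bond (Et2O, rt, dark), again anti to the silyloxymethyl group, should give the 1-pyrazoline 1-{1-methyl-6-[(triethylsilyloxy)methyl]-2,3-diazabicyclo[3.1.0]hex-2-en-4-yl}ethan-1-one F5. Photolysis (350 nm, pentane, −20 °C) should then extrude nitrogen and close the bicyclobutane 8.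

Step 14. Acylation of the two neopentylic hydroxyls may stay incomplete, and forcing conditions may isomerise the (Z)-acyl group or move the acetate. The fallback builds the double bonds on the molecule; it sets out from 21 and returns at 23. Esterification of both hydroxyls with 2-[bis(2,2,2-trifluoroethoxy)phosphoryl]propanoic acid (DCC, DMAP), a saturated acid that can be activated hard without isomerisation, should give the bis-phosphonate F6. Still–Gennari olefination with acetaldehyde (KN(SiMe3)2, 18-crown-6, THF, −78 °C) should then form both (Z)-2-methylbut-2-enoates.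

Further compounds
F1 | step 7 | 1,4-dibromo-4-methylpentan-3-one | BrCCC(=O)C(C)(C)Br
F2 | step 7 | 1-{3-bromo-2-(5-bromo-2-methyl-3-oxopentan-2-yl)-3-methyl-4-[(triethylsilyloxy)methyl]cyclobutyl}ethan-1-one, chain trans to acetyl and silyloxymethyl | CC1(Br)[C@@H](CO[Si](CC)(CC)CC)[C@H](C(C)(C)C(=O)CCBr)[C@H]1C(C)=O
F3 | step 7 | 4-{2-acetyl-3-bromo-3-methyl-4-[(triethylsilyloxy)methyl]cyclobutyl}-4-methylpent-1-en-3-one | CC1(Br)[C@@H](CO[Si](CC)(CC)CC)[C@H](C(C)(C)C(=O)C=C)[C@H]1C(C)=O
F4 | step 7 | 8-acetyl-2,2,6-trimethyl-7-[(triethylsilyloxy)methyl]bicyclo[4.1.1]octan-3-one | O=C1CC[C@]2(C)[C@@H](CO[Si](CC)(CC)CC)[C@@H]([C@H]2C(C)=O)C1(C)C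
F5 | step 5 | 1-{1-methyl-6-[(triethylsilyloxy)methyl]-2,3-diazabicyclo[3.1.0]hex-2-en-4-yl}ethan-1-one | CC(=O)C1N=N[C@]2(C)[C@@H](CO[Si](CC)(CC)CC)[C@H]12
F6 | step 14 | 4-acetoxy-2,6,6,9-tetramethyl-11-oxotricyclo[5.4.0.0(2,8)]undecane-3,5-diyl bis{2-[bis(2,2,2-trifluoroethoxy)phosphoryl]propanoate} | CC(C(=O)O[C@@H]1[C@@H](OC(C)=O)[C@@H](OC(=O)C(C)P(=O)(OCC(F)(F)F)OCC(F)(F)F)[C@]2(C)[C@@H]3[C@@H]([C@H]2C(=O)C[C@H]3C)C1(C)C)P(=O)(OCC(F)(F)F)OCC(F)(F)F
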